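## Retrosynthetic overview

1. The last bond made is C(sp3)–C(sp2) between the CH2CH2 arm on the dioxane and the trisubstituted alkene: 9-BBN hydroboration of vinyl dioxane 19, then Suzuki–Miyaura coupling with (E)-alkenyl iodide 35.
2. In 19 the vinyl group comes from a methyl carbinol and the ester from a terminal alkene. The 1,2-dioxane ring closes by 6-exo attack of a secondary hydroperoxide on a (2R,3R)-trisubstituted epoxide, with inversion at the tertiary carbon.
3. The open-chain precursor carries the hydroperoxide as a monoperoxyketal, installed by SN2 inversion of the anti alcohol from Brown crotylation of (4E)-4-methylhex-4-enal (Johnson–Claisen); the epoxide comes from Shi epoxidation.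
4. In 35 the (E)-alkenyl iodide comes from Zr-catalysed carboalumination/iodination of a butynyl chain attached by Stork–Danheiser addition to a vinylogous ester.
5. Ring order: the cyclohexenone ring is made first in its own branch (step 10), the 1,2-dioxane ring in the other branch (step 6); no ring is formed after the coupling.

## Route

**Step 1**
Reactants: 1 3-methylbut-3-en-2-ol (racemic); 2 1,1,1-trimethoxyethane
Product: 4 methyl (4E)-4-methylhex-4-enoate, via mixed ketene acetal 3 (not isolated)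
Conditions: 2 (4 equiv), EtCO2H (cat.), 110–125 °C, MeOH distilled off
Reagents that add atoms: none
Why: Johnson–Claisen orthoester rearrangement through a chair transition state with the carbinol methyl equatorial gives the (E)-trisubstituted alkene (typically ≥95:5) and erases the stereocentre of 1.

**Step 2**
Reactants: 4 methyl (4E)-4-methylhex-4-enoate
Product: 5 (4E)-4-methylhex-4-enal
Conditions: i-Bu2AlH (1.05 equiv), CH2Cl2, −78 °C; aq. KNaC4H4O6
Reagents that add atoms: none
Why: Low-temperature half-reduction of the ester stops at the tetrahedral aluminate, which releases the aldehyde on work-up.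

**Step 3**
Reactants: 5 (4E)-4-methylhex-4-enal; 6 (2E)-but-2-ene
Product: 10 (3S,4R,7E)-3,7-dimethylnona-1,7-dien-4-ol, via crotylpotassium 7 (not isolated), via crotylborane 8 (not isolated), via borinate ester 9 (not isolated)
Conditions: 6, KOt-Bu, n-BuLi, THF, −78 → −45 °C; (−)-B-methoxydiisopinocampheylborane [(−)-Ipc2BOMe, from (+)-α-pinene], −78 °C; BF3·OEt2; 5, −78 °C; then NaOH, H2O2, rt
Reagents that add atoms: none
Why: Brown asymmetric crotylboration: the (E)-crotylborane reacts through a closed chair transition state to give the anti product, and the (+)-α-pinene-derived Ipc groups direct Si-face attack, which sets 3S,4R.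

**Step 4**
Reactants: 10 (3S,4R,7E)-3,7-dimethylnona-1,7-dien-4-ol
Product: 12 (3S,4S,7E)-4-[(2-methoxypropan-2-yl)peroxy]-3,7-dimethylnona-1,7-diene, via triflate 11 (not isolated)
Conditions: Tf2O, 2,6-lutidine, CH2Cl2, −78 °C; then added to KOOC(CH3)2OCH3 (from the hydroperoxide and KOt-Bu), THF, −78 → 0 °C
Reagents that add atoms: 2-methoxypropan-2-yl hydroperoxide, COC(C)(C)OO
Why: SN2 alkylation of a monoperoxyketal anion (a weakly basic α-effect nucleophile) by the secondary triflate inverts C4 to S, which is the C3 configuration of the target.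

**Step 5**
Reactants: 12 (3S,4S,7E)-4-[(2-methoxypropan-2-yl)peroxy]-3,7-dimethylnona-1,7-diene
Product: 13 (2R,3R)-2-[(3S,4S)-3-[(2-methoxypropan-2-yl)peroxy]-4-methylhex-5-en-1-yl]-2,3-dimethyloxirane
Conditions: 1,2:4,5-di-O-isopropylidene-β-D-erythro-2,3-hexodiulo-2,6-pyranose (0.3 equiv), KHSO5 (as 2KHSO5·KHSO4·K2SO4), K2CO3, Bu4NHSO4, MeCN/CH2(OMe)2, aq. Na2B4O7 buffer (pH ≈ 10.5), 0 °C
Reagents that add atoms: potassium peroxymonosulfate, KHSO5, [K+].[O-]S(=O)(=O)OO
Why: Shi epoxidation: the dioxirane of the D-fructose-derived ketone attacks only the electron-rich trisubstituted alkene (the vinyl group is much slower) through the spiro transition state, giving the (R,R)-epoxide under reagent control.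

**Step 6**
Reactants: 13 (2R,3R)-2-[(3S,4S)-3-[(2-methoxypropan-2-yl)peroxy]-4-methylhex-5-en-1-yl]-2,3-dimethyloxirane
Product: 15 (1R)-1-[(3S,6S)-6-[(2S)-but-3-en-2-yl]-3-methyl-1,2-dioxan-3-yl]ethan-1-ol, via hydroperoxy epoxide 14 (not isolated)
Conditions: (1S)-(+)-10-camphorsulfonic acid (0.1 equiv), MeOH (5 equiv), CH2Cl2, 0 °C → rt
Reagents that add atoms: none
Why: Acid transketalisation frees the hydroperoxide, which opens the protonated epoxide by 6-exo attack at the tertiary carbon with inversion, closing the 1,2-dioxane and fixing the quaternary peroxide carbon; minor diastereomers from steps 3 and 5 are removed by chromatography here.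

**Step 7**
Reactants: 15 (1R)-1-[(3S,6S)-6-[(2S)-but-3-en-2-yl]-3-methyl-1,2-dioxan-3-yl]ethan-1-ol
Product: 17 (2R)-2-[(3S,6S)-6-[(1R)-1-hydroxyethyl]-6-methyl-1,2-dioxan-3-yl]propanoic acid, via aldehyde 16 (not isolated)
Conditions: O3, MeCN/H2O (9:1), 0 °C; N2 purge; then NaClO2, NaH2PO4, 0 °C → rt
Reagents that add atoms: ozone, [O-][O+]=O; sodium chlorite, NaClO2, [Na+].[O-]Cl=O
Why: Ozonolysis in wet acetonitrile gives the aldehyde directly and a one-pot Pinnick oxidation takes it to the acid under buffered, non-basic conditions that leave the dialkyl peroxide, the alcohol and the α-stereocentre untouched.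

**Step 8**
Reactants: 17 (2R)-2-[(3S,6S)-6-[(1R)-1-hydroxyethyl]-6-methyl-1,2-dioxan-3-yl]propanoic acid
Product: 18 methyl (2R)-2-[(3S,6S)-6-[(1R)-1-hydroxyethyl]-6-methyl-1,2-dioxan-3-yl]propanoate
Conditions: Me3SiCHN2, MeOH/toluene, 0 °C
Reagents that add atoms: (trimethylsilyl)diazomethane, C[Si](C)(C)C=[N+]=[N-]
Why: Diazoalkane esterification methylates only the carboxylic acid, without base and without touching the β-peroxy stereocentres.

**Step 9**
Reactants: 18 methyl (2R)-2-[(3S,6S)-6-[(1R)-1-hydroxyethyl]-6-methyl-1,2-dioxan-3-yl]propanoate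
Product: 19 methyl (2R)-2-[(3S,6S)-6-ethenyl-6-methyl-1,2-dioxan-3-yl]propanoate
Conditions: methyl N-(triethylammoniosulfonyl)carbamate (Burgess reagent), toluene, 70 °C
Reagents that add atoms: none
Why: Burgess dehydration (syn Ei elimination of the sulfamate) can only remove a hydrogen from the methyl group, since the neighbouring carbon is quaternary, so the vinyl group is the only alkene possible.

**Step 10**
Reactants: 20 3-methylbutan-2-one; 21 methyl prop-2-enoate
Product: 23 4,4-dimethylcyclohexane-1,3-dione, via keto ester 22 (not isolated)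
Conditions: KOt-Bu (1.1 equiv), t-BuOH/THF, 0 °C → reflux; then aq. HCl
Reagents that add atoms: none
Why: Reversible Michael addition at the more substituted α-carbon followed by intramolecular Claisen condensation is funnelled to this dione because only it forms a stabilised 1,3-dione enolate.

**Step 11**
Reactants: 23 4,4-dimethylcyclohexane-1,3-dione
Product: 24 2,4,4-trimethylcyclohexane-1,3-dione
Conditions: MeI, NaOH, H2O/1,4-dioxane, reflux
Reagents that add atoms: iodomethane, CI
Why: C-alkylation of the 1,3-dione enolate at the carbon between the carbonyls.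

**Step 12**
Reactants: 24 2,4,4-trimethylcyclohexane-1,3-dione
Product: 25 3-ethoxy-2,6,6-trimethylcyclohex-2-en-1-one
Conditions: EtOH, p-toluenesulfonic acid monohydrate (cat.), toluene, reflux, Dean–Stark
Reagents that add atoms: ethanol, CCO
Why: Acid-catalysed enol etherification takes place at the carbonyl remote from the gem-dimethyl group, giving the vinylogous ester whose free carbonyl sits next to the quaternary carbon.

**Step 13**
Reactants: 26 4-bromobut-1-yne
Product: 27 (4-bromobut-1-yn-1-yl)trimethylsilane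
Conditions: n-BuLi (1.0 equiv), THF, −78 °C; then Me3SiCl, −78 °C → rt
Reagents that add atoms: chlorotrimethylsilane, C[Si](C)(C)Cl
Why: Deprotonation of the terminal alkyne is much faster than attack on the primary bromide at −78 °C, and C-silylation masks the acidic C–H for the Grignard step.

**Step 14**
Reactants: 25 3-ethoxy-2,6,6-trimethylcyclohex-2-en-1-one; 27 (4-bromobut-1-yn-1-yl)trimethylsilane
Product: 30 2,4,4-trimethyl-3-[4-(trimethylsilyl)but-3-yn-1-yl]cyclohex-2-en-1-one, via Grignard reagent 28 (not isolated), via tertiary carbinol 29 (not isolated)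
Conditions: 27, Mg, THF, 40 °C; anhydrous CeCl3, THF, −78 °C; 25, −78 → 0 °C; then 1 M aq. HCl, rt
Reagents that add atoms: none
Why: Stork–Danheiser sequence: cerium-promoted 1,2-addition to the vinylogous ester and acid hydrolysis with 1,3-carbonyl transposition place the side chain on the enone β-carbon next to the gem-dimethyl group.

**Step 15**
Reactants: 30 2,4,4-trimethyl-3-[4-(trimethylsilyl)but-3-yn-1-yl]cyclohex-2-en-1-one
Product: 32 3-(but-3-yn-1-yl)-2,4,4-trimethylcyclohex-2-en-1-ol (racemic), via silylated allylic alcohol 31 (not isolated)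
Conditions: NaBH4, CeCl3·7H2O, MeOH, 0 °C; then K2CO3, rt
Reagents that add atoms: none
Why: Luche 1,2-reduction masks the ketone as an allylic alcohol (needed because Me3Al adds to ketones) and methanolic carbonate cleaves the alkynyl C–Si bond in the same pot.

**Step 16**
Reactants: 32 3-(but-3-yn-1-yl)-2,4,4-trimethylcyclohex-2-en-1-ol (racemic)
Product: 34 3-[(3E)-4-iodo-3-methylbut-3-en-1-yl]-2,4,4-trimethylcyclohex-2-en-1-ol (racemic), via alkenylalane 33 (not isolated)
Conditions: Me3Al (3 equiv), (C5H5)2ZrCl2 (0.25 equiv), CH2Cl2, 0 °C → rt; then I2, THF, −30 → 0 °C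
Reagents that add atoms: trimethylaluminium, Me3Al, C[Al](C)C; iodine, II
Why: Negishi zirconium-catalysed carboalumination adds methyl and aluminium syn across the terminal alkyne with aluminium at the terminus, and iodinolysis with retention gives the (E)-alkenyl iodide (>98:2).

**Step 17**
Reactants: 34 3-[(3E)-4-iodo-3-methylbut-3-en-1-yl]-2,4,4-trimethylcyclohex-2-en-1-ol (racemic)
Product: 35 3-[(3E)-4-iodo-3-methylbut-3-en-1-yl]-2,4,4-trimethylcyclohex-2-en-1-one
Conditions: Dess–Martin periodinane, CH2Cl2, 0 °C → rt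
Reagents that add atoms: none
Why: Dess–Martin oxidation of the allylic alcohol restores the enone, removes the racemic carbinol centre and leaves the alkenyl iodide intact.

**Step 18**
Reactants: 19 methyl (2R)-2-[(3S,6S)-6-ethenyl-6-methyl-1,2-dioxan-3-yl]propanoate; 35 3-[(3E)-4-iodo-3-methylbut-3-en-1-yl]-2,4,4-trimethylcyclohex-2-en-1-one
Product: 37 methyl (2R)-2-[(3S,6R)-6-methyl-6-[(3E)-4-methyl-6-(2,6,6-trimethyl-3-oxocyclohex-1-en-1-yl)hex-3-en-1-yl]-1,2-dioxan-3-yl]propanoate, via alkylborane 36 (not isolated)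
Conditions: 9-borabicyclo[3.3.1]nonane dimer (1.3 equiv B–H), THF, 0 °C → rt; then 3 M aq. K3PO4, 35, PdCl2(dppf) [dppf = 1,1'-bis(diphenylphosphino)ferrocene] (5 mol%), AsPh3 (10 mol%), DMF, rt, degassed
Reagents that add atoms: none
Why: Anti-Markovnikov hydroboration of the vinyl group and B-alkyl Suzuki–Miyaura coupling join the two halves with retention of the (E)-geometry; dialkyl peroxides are known to survive hydroboration and palladium cross-coupling, and no stereocentre is touched.

## Compound list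

1 | 3-methylbut-3-en-2-ol (racemic) | C=C(C)C(C)O | starting material
2 | 1,1,1-trimethoxyethane | CC(OC)(OC)OC | starting material
3 | 3-[(1-methoxyethenyl)oxy]-2-methylbut-1-ene | C=C(OC)OC(C)C(C)=C | intermediate
4 | methyl (4E)-4-methylhex-4-enoate | COC(=O)CC/C(C)=C/C | intermediate
5 | (4E)-4-methylhex-4-enal | O=CCC/C(C)=C/C | intermediate
6 | (2E)-but-2-ene | C/C=C/C | starting material
7 | [(2E)-but-2-en-1-yl]potassium | C/C=C/C[K] | intermediate
8 | [(2E)-but-2-en-1-yl]bis[(1R,2S,3R,5R)-2,6,6-trimethylbicyclo[3.1.1]heptan-3-yl]borane | C/C=C/CB([C@@H]1C[C@@H]2C[C@H]([C@H]1C)C2(C)C)[C@@H]1C[C@@H]2C[C@H]([C@H]1C)C2(C)C | intermediate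
9 | (3S,4R,7E)-3,7-dimethylnona-1,7-dien-4-yl bis[(1R,2S,3R,5R)-2,6,6-trimethylbicyclo[3.1.1]heptan-3-yl]borinate | C=C[C@H](C)[C@@H](CC/C(C)=C/C)OB([C@@H]1C[C@@H]2C[C@H]([C@H]1C)C2(C)C)[C@@H]1C[C@@H]2C[C@H]([C@H]1C)C2(C)C | intermediate
10 | (3S,4R,7E)-3,7-dimethylnona-1,7-dien-4-ol | C=C[C@H](C)[C@H](O)CC/C(C)=C/C | intermediate
11 | (3S,4R,7E)-3,7-dimethylnona-1,7-dien-4-yl trifluoromethanesulfonate | C=C[C@H](C)[C@H](OS(=O)(=O)C(F)(F)F)CC/C(C)=C/C | intermediate
12 | (3S,4S,7E)-4-[(2-methoxypropan-2-yl)peroxy]-3,7-dimethylnona-1,7-diene | C=C[C@H](C)[C@@H](OOC(C)(C)OC)CC/C(C)=C/C | intermediate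
13 | (2R,3R)-2-[(3S,4S)-3-[(2-methoxypropan-2-yl)peroxy]-4-methylhex-5-en-1-yl]-2,3-dimethyloxirane | C=C[C@H](C)[C@@H](OOC(C)(C)OC)CC[C@@]1(C)O[C@@H]1C | intermediate
14 | (2R,3R)-2-[(3S,4S)-3-hydroperoxy-4-methylhex-5-en-1-yl]-2,3-dimethyloxirane | C=C[C@H](C)[C@@H](OO)CC[C@@]1(C)O[C@@H]1C | intermediate
15 | (1R)-1-[(3S,6S)-6-[(2S)-but-3-en-2-yl]-3-methyl-1,2-dioxan-3-yl]ethan-1-ol | C=C[C@H](C)[C@@H]1CC[C@@](C)([C@H](O)C)OO1 | intermediate
16 | (2R)-2-[(3S,6S)-6-[(1R)-1-hydroxyethyl]-6-methyl-1,2-dioxan-3-yl]propanal | O=C[C@H](C)[C@@H]1CC[C@@](C)([C@H](O)C)OO1 | intermediate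
17 | (2R)-2-[(3S,6S)-6-[(1R)-1-hydroxyethyl]-6-methyl-1,2-dioxan-3-yl]propanoic acid | OC(=O)[C@H](C)[C@@H]1CC[C@@](C)([C@H](O)C)OO1 | intermediate
18 | methyl (2R)-2-[(3S,6S)-6-[(1R)-1-hydroxyethyl]-6-methyl-1,2-dioxan-3-yl]propanoate | COC(=O)[C@H](C)[C@@H]1CC[C@@](C)([C@H](O)C)OO1 | intermediate
19 | methyl (2R)-2-[(3S,6S)-6-ethenyl-6-methyl-1,2-dioxan-3-yl]propanoate | COC(=O)[C@H](C)[C@@H]1CC[C@@](C)(C=C)OO1 | intermediate
20 | 3-methylbutan-2-one | CC(=O)C(C)C | starting material
21 | methyl prop-2-enoate | C=CC(=O)OC | starting material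
22 | methyl 4,4-dimethyl-5-oxohexanoate | COC(=O)CCC(C)(C)C(C)=O | intermediate
23 | 4,4-dimethylcyclohexane-1,3-dione | CC1(C)CCC(=O)CC1=O | intermediate
24 | 2,4,4-trimethylcyclohexane-1,3-dione | CC1C(=O)CCC(C)(C)C1=O | intermediate
25 | 3-ethoxy-2,6,6-trimethylcyclohex-2-en-1-one | CCOC1=C(C)C(=O)C(C)(C)CC1 | intermediate
26 | 4-bromobut-1-yne | C#CCCBr | starting material
27 | (4-bromobut-1-yn-1-yl)trimethylsilane | C[Si](C)(C)C#CCCBr | intermediate
28 | bromo[4-(trimethylsilyl)but-3-yn-1-yl]magnesium | C[Si](C)(C)C#CCC[Mg]Br | intermediate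
29 | 3-ethoxy-2,6,6-trimethyl-1-[4-(trimethylsilyl)but-3-yn-1-yl]cyclohex-2-en-1-ol (racemic) | CCOC1=C(C)C(O)(CCC#C[Si](C)(C)C)C(C)(C)CC1 | intermediate
30 | 2,4,4-trimethyl-3-[4-(trimethylsilyl)but-3-yn-1-yl]cyclohex-2-en-1-one | CC1=C(CCC#C[Si](C)(C)C)C(C)(C)CCC1=O | intermediate
31 | 2,4,4-trimethyl-3-[4-(trimethylsilyl)but-3-yn-1-yl]cyclohex-2-en-1-ol (racemic) | CC1=C(CCC#C[Si](C)(C)C)C(C)(C)CCC1O | intermediate
32 | 3-(but-3-yn-1-yl)-2,4,4-trimethylcyclohex-2-en-1-ol (racemic) | CC1=C(CCC#C)C(C)(C)CCC1O | intermediate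
33 | {(1E)-4-[3-(dimethylalumanyloxy)-2,6,6-trimethylcyclohex-1-en-1-yl]-2-methylbut-1-en-1-yl}dimethylalumane (racemic) | CC1=C(CC/C(C)=C/[Al](C)C)C(C)(C)CCC1O[Al](C)C | intermediate
34 | 3-[(3E)-4-iodo-3-methylbut-3-en-1-yl]-2,4,4-trimethylcyclohex-2-en-1-ol (racemic) | CC1=C(CC/C(C)=C/I)C(C)(C)CCC1O | intermediate
35 | 3-[(3E)-4-iodo-3-methylbut-3-en-1-yl]-2,4,4-trimethylcyclohex-2-en-1-one | CC1=C(CC/C(C)=C/I)C(C)(C)CCC1=O | intermediate
36 | methyl (2R)-2-[(3S,6R)-6-[2-(9-borabicyclo[3.3.1]nonan-9-yl)ethyl]-6-methyl-1,2-dioxan-3-yl]propanoate | COC(=O)[C@H](C)[C@@H]1CC[C@@](C)(CCB2C3CCCC2CCC3)OO1 | intermediate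
37 | methyl (2R)-2-[(3S,6R)-6-methyl-6-[(3E)-4-methyl-6-(2,6,6-trimethyl-3-oxocyclohex-1-en-1-yl)hex-3-en-1-yl]-1,2-dioxan-3-yl]propanoate | COC(=O)[C@H](C)[C@@H]1CC[C@@](C)(CC/C=C(\C)CCC2=C(C)C(=O)CCC2(C)C)OO1 | target

## Step count and risks

Total step count: 18.
Longest linear sequence: 10 steps (steps 1–9, then 18). The enone half needs 8 steps to the coupling (steps 10–12 and 14–17, then 18, with step 13 feeding step 14).

**Step 4 (peroxide SN2 on a β-branched secondary triflate).** E2 elimination towards the conjugated diene or ionisation of the triflate can compete. The fallback sets out from 10 and comes back at 15, reversing the order of the two C–O bond formations. Alcohol 10 is mesylated (MsCl, Et3N) to (3S,4R,7E)-3,7-dimethylnona-1,7-dien-4-yl methanesulfonate F1. Shi epoxidation as in step 5 gives (3R,4S)-1-[(2R,3R)-2,3-dimethyloxiran-2-yl]-4-methylhex-5-en-3-yl methanesulfonate F2. Ethereal H2O2 with catalytic MoO2(acac)2 opens the epoxide at the tertiary carbon with inversion to (3S,4R,7S,8R)-7-hydroperoxy-8-hydroxy-3,7-dimethylnon-1-en-4-yl methanesulfonate F3. KOt-Bu in THF at 0 °C then closes the dioxane by intramolecular 6-exo SN2 displacement of the mesylate (inversion at C4) and delivers 15.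

**Step 9 (dehydration of a hindered methyl carbinol).** Slow elimination or ion-pair rearrangement is possible next to the quaternary centre. The fallback sets out from 18 and comes back at 19, replacing dehydration by an oxidation–enol triflate–reduction sequence. Dess–Martin oxidation gives methyl (2R)-2-[(3S,6S)-6-acetyl-6-methyl-1,2-dioxan-3-yl]propanoate F4. Kinetic enolisation of the methyl ketone with KN(SiMe3)2 at −78 °C and trapping with PhNTf2 gives methyl (2R)-2-[(3S,6S)-6-methyl-6-{1-[(trifluoromethanesulfonyl)oxy]ethenyl}-1,2-dioxan-3-yl]propanoate F5. Palladium-catalysed formate reduction (Pd(OAc)2, PPh3, HCO2H, n-Bu3N, DMF, 40 °C) replaces the triflate by hydrogen and gives 19.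

**Step 18 (alkylborane and palladium/base in the presence of the peroxide).** The borane near the O–O bond or the basic cross-coupling medium may damage the dioxane. The fallback sets out from 19 and comes back at 37, moving the nucleophile from boron to zinc and removing the base. Hydroboration with immediate oxidation (9-BBN; then NaBO3·4H2O) gives methyl (2R)-2-[(3S,6S)-6-(2-hydroxyethyl)-6-methyl-1,2-dioxan-3-yl]propanoate F6. Preformed Ph3P·I2 with imidazole gives methyl (2R)-2-[(3S,6S)-6-(2-iodoethyl)-6-methyl-1,2-dioxan-3-yl]propanoate F7. Zinc dust with LiCl in THF gives iodo{2-[(3S,6S)-6-[(2R)-1-methoxy-1-oxopropan-2-yl]-3-methyl-1,2-dioxan-3-yl]ethyl}zinc F8. Negishi coupling of this reagent with 35 (Pd(PPh3)4, THF, rt) gives 37.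

## Further compounds

F1 | step 4 | (3S,4R,7E)-3,7-dimethylnona-1,7-dien-4-yl methanesulfonate | C=C[C@H](C)[C@H](OS(C)(=O)=O)CC/C(C)=C/C
F2 | step 4 | (3R,4S)-1-[(2R,3R)-2,3-dimethyloxiran-2-yl]-4-methylhex-5-en-3-yl methanesulfonate | C=C[C@H](C)[C@H](OS(C)(=O)=O)CC[C@@]1(C)O[C@@H]1C
F3 | step 4 | (3S,4R,7S,8R)-7-hydroperoxy-8-hydroxy-3,7-dimethylnon-1-en-4-yl methanesulfonate | C=C[C@H](C)[C@H](OS(C)(=O)=O)CC[C@](C)(OO)[C@H](O)C
F4 | step 9 | methyl (2R)-2-[(3S,6S)-6-acetyl-6-methyl-1,2-dioxan-3-yl]propanoate | COC(=O)[C@H](C)[C@@H]1CC[C@@](C)(C(C)=O)OO1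
F5 | step 9 | methyl (2R)-2-[(3S,6S)-6-methyl-6-{1-[(trifluoromethanesulfonyl)oxy]ethenyl}-1,2-dioxan-3-yl]propanoate | COC(=O)[C@H](C)[C@@H]1CC[C@@](C)(C(=C)OS(=O)(=O)C(F)(F)F)OO1
F6 | step 18 | methyl (2R)-2-[(3S,6S)-6-(2-hydroxyethyl)-6-methyl-1,2-dioxan-3-yl]propanoate | COC(=O)[C@H](C)[C@@H]1CC[C@@](C)(CCO)OO1
F7 | step 18 | methyl (2R)-2-[(3S,6S)-6-(2-iodoethyl)-6-methyl-1,2-dioxan-3-yl]propanoate | COC(=O)[C@H](C)[C@@H]1CC[C@@](C)(CCI)OO1
F8 | step 18 | iodo{2-[(3S,6S)-6-[(2R)-1-methoxy-1-oxopropan-2-yl]-3-methyl-1,2-dioxan-3-yl]ethyl}zinc | COC(=O)[C@H](C)[C@@H]1CC[C@@](C)(CC[Zn]I)OO1
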